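**Retrosynthetic overview**
1. 17 ⇒ o‑quinol 14 + enol silane 13: C6–CH2 bond by an anti‑selective 1,6‑addition (last step, sets C6).
2. 14 ⇒ phenol 10: C7–O bond by asymmetric hydroxylative dearomatization of ring B (key step, sets C7).
3. 10 ⇒ aldehyde 8: O2–C3 bond by 6‑endo cycloisomerization with hydride transfer to C1 (closes ring A).
4. 8 ⇒ 3 + 6 (Sonogashira); 3 ⇒ 1 (ortho‑formylation); 6 ⇒ 4 + 5; 13 ⇒ 11.
5. Ring order: ring B is bought as a benzene ring; ring A (pyran) is closed onto it in step 4; ring B is dearomatised in step 6.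

Locants follow isochromene numbering: C1 (OCH2), O2, C3 (propenyl), C4, C4a, C5, C6, C7, C8 (C=O), C8a. The target is (6S,7S), with the C7 hydroxyl trans to the C6 side chain.

Assumption: the facial sense of the chiral iodyl reagent in step 6 is assigned by analogy with its use on simple 2‑alkylphenols; if it proves opposite, the mirror‑image reagent from (R)‑valinol is used.

**Step 1**
Reactants: 1 5‑bromo‑2‑methylphenol
Product: 3 6‑bromo‑2‑hydroxy‑3‑methylbenzaldehyde, via 3‑bromo‑2‑(hydroxymethyl)‑6‑methylphenol 2 (not isolated)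
Conditions: (CH2O)n (6 equiv), MgCl2 (2 equiv), Et3N (4 equiv), MeCN, reflux
Reagents that add atoms: paraformaldehyde (formaldehyde), C=O
Why: Magnesium‑phenoxide‑directed ortho‑formylation (Casnati–Skattebøl reaction): formaldehyde is delivered inside the Mg chelate only ortho to the phenol, the methyl group blocks one ortho carbon so the carbon between OH and Br is hydroxymethylated (2), and a second formaldehyde oxidises 2 by hydride transfer.

**Step 2**
Reactants: 4 (E)‑1‑bromoprop‑1‑ene; 5 ethynyltrimethylsilane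
Product: 6 trimethyl[(3E)‑pent‑3‑en‑1‑yn‑1‑yl]silane
Conditions: Pd(PPh3)2Cl2 (2 mol %), CuI (4 mol %), iPr2NH, THF, 0 °C → rt
Reagents that add atoms: none
Why: Sonogashira coupling of a vinyl bromide proceeds with retention of the E geometry, and the silyl cap makes the volatile enyne easy to handle.

**Step 3**
Reactants: 3 6‑bromo‑2‑hydroxy‑3‑methylbenzaldehyde; 6 trimethyl[(3E)‑pent‑3‑en‑1‑yn‑1‑yl]silane
Product: 8 2‑hydroxy‑3‑methyl‑6‑[(3E)‑pent‑3‑en‑1‑yn‑1‑yl]benzaldehyde, via (3E)‑pent‑3‑en‑1‑yne 7 (not isolated)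
Conditions: Pd(PPh3)2Cl2 (3 mol %), CuI (6 mol %), CsF (2.5 equiv), Et3N/DMF, H2O (2 equiv), 50 °C, sealed
Reagents that add atoms: none
Why: One‑pot desilylation–Sonogashira coupling: fluoride releases the volatile enyne 7 in the flask and it couples at once with the aryl bromide, whose oxidative addition is helped by the ortho formyl group, while the free phenol is tolerated.

**Step 4**
Reactants: 8 2‑hydroxy‑3‑methyl‑6‑[(3E)‑pent‑3‑en‑1‑yn‑1‑yl]benzaldehyde
Product: 10 7‑methyl‑3‑[(1E)‑prop‑1‑en‑1‑yl]‑1H‑isochromen‑8‑ol, via quinoid 7‑methyl‑3‑[(1E)‑prop‑1‑en‑1‑yl]‑8H‑isochromen‑8‑one 9 (not isolated)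
Conditions: AgOTf (5 mol %), (PhO)2PO2H (10 mol %), diethyl 2,6‑dimethyl‑1,4‑dihydropyridine‑3,5‑dicarboxylate (Hantzsch ester, 1.2 equiv), CH2Cl2, rt
Reagents that add atoms: none
Why: Domino cycloisomerization–transfer hydrogenation of an o‑alkynylbenzaldehyde: silver‑activated 6‑endo‑dig attack of the formyl oxygen on the enyne forms the O2–C3 bond of ring A (6‑endo because a benzopyrylium, here its neutral quinoid form 9, results), and the dihydropyridine delivers hydride to C1, which restores the phenol.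

**Step 5**
Reactants: 11 nonan‑2‑one
Product: 13 trimethyl(non‑1‑en‑2‑yloxy)silane, via lithium non‑1‑en‑2‑olate 12 (not isolated)
Conditions: LiN(iPr)2 (1.1 equiv), THF, −78 °C; then Me3SiCl, −78 °C → rt
Reagents that add atoms: chlorotrimethylsilane, C[Si](C)(C)Cl
Why: Kinetic deprotonation of the methyl ketone at CH3 by the hindered amide base followed by O‑silylation gives the less substituted enol silane regioselectively.

**Step 6**
Reactants: 10 7‑methyl‑3‑[(1E)‑prop‑1‑en‑1‑yl]‑1H‑isochromen‑8‑ol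
Product: 14 (7S)‑7‑hydroxy‑7‑methyl‑3‑[(1E)‑prop‑1‑en‑1‑yl]‑1H‑isochromen‑8(7H)‑one
Conditions: (S)‑2‑(2‑iodylphenyl)‑4‑(propan‑2‑yl)‑4,5‑dihydro‑1,3‑oxazole (1.2 equiv), CH2Cl2, −20 → 0 °C; aq. NaHCO3 work‑up at 0 °C; used at once
Reagents that add atoms: (S)‑2‑(2‑iodylphenyl)‑4‑(propan‑2‑yl)‑4,5‑dihydro‑1,3‑oxazole, CC(C)[C@H]1COC(=N1)c1ccccc1I(=O)=O
Why: Hydroxylative phenol dearomatization with a chiral iodyl arene (pentavalent iodine): the phenol exchanges onto iodine and the iodyl oxygen is delivered within the complex to ortho carbon C7, which is methyl‑substituted, para to the enol ether donor and less hindered than ring‑fusion carbon C8a, forming the C7–O bond, and the oxazoline substituent shields one face so that oxygen enters on the Si face of C7 and gives the 7S carbinol (reagent control).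

**Step 7**
Reactants: 14 (7S)‑7‑hydroxy‑7‑methyl‑3‑[(1E)‑prop‑1‑en‑1‑yl]‑1H‑isochromen‑8(7H)‑one; 13 trimethyl(non‑1‑en‑2‑yloxy)silane
Product: 17 (6S,7S)‑7‑hydroxy‑7‑methyl‑6‑(2‑oxononyl)‑3‑[(1E)‑prop‑1‑en‑1‑yl]‑6,7‑dihydro‑1H‑isochromen‑8(5H)‑one, via O‑trimethylsilyl o‑quinol 15 (not isolated), via bis(trimethylsilyl) 1,6‑adduct 16 (not isolated)
Conditions: 13 (3 equiv), Bu4N[Ph3SiF2] (10 mol %), THF, −78 → −40 °C; then 1 M HCl, THF, 0 °C
Reagents that add atoms: none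
Why: Proposed new method: fluoride‑initiated, silyl‑transfer vinylogous Mukaiyama–Michael 1,6‑addition to an o‑quinol, in which the first equivalent of 13 caps the tertiary OH as silyl ether 15 (no alkoxide‑directed syn delivery, no α‑ketol shift), the ammonium enolate attacks the neutral dienone at C6, the only unhindered acceptor carbon (C4a is fully substituted, C8 is flanked by two fully substituted carbons, C3 is an ester‑like alkoxy carbon that stays unreactive without Lewis acid), on the Re face anti to the C7–OSiMe3 bond (steric shielding plus σ*C–O alignment, as in additions to 4‑silyloxycyclohexenones) so that C6 is set trans to oxygen, the dienolate is O‑silylated by 13 (chain transfer) to give 16, and acid protonates C5 and frees both oxygens; the closest known reactions are fluoride‑catalysed Michael additions of enol silanes to enones and organocopper 1,6‑additions to 2,4‑dienones.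

**Compound list**
1 | 5‑bromo‑2‑methylphenol | Cc1ccc(Br)cc1O | starting material
2 | 3‑bromo‑2‑(hydroxymethyl)‑6‑methylphenol | Cc1ccc(Br)c(CO)c1O | intermediate
3 | 6‑bromo‑2‑hydroxy‑3‑methylbenzaldehyde | Cc1ccc(Br)c(C=O)c1O | intermediate
4 | (E)‑1‑bromoprop‑1‑ene | C/C=C/Br | starting material
5 | ethynyltrimethylsilane | C#C[Si](C)(C)C | starting material
6 | trimethyl[(3E)‑pent‑3‑en‑1‑yn‑1‑yl]silane | C/C=C/C#C[Si](C)(C)C | intermediate
7 | (3E)‑pent‑3‑en‑1‑yne | C/C=C/C#C | intermediate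
8 | 2‑hydroxy‑3‑methyl‑6‑[(3E)‑pent‑3‑en‑1‑yn‑1‑yl]benzaldehyde | C/C=C/C#Cc1ccc(C)c(O)c1C=O | intermediate
9 | 7‑methyl‑3‑[(1E)‑prop‑1‑en‑1‑yl]‑8H‑isochromen‑8‑one | C/C=C/C1=CC2=CC=C(C)C(=O)C2=CO1 | intermediate
10 | 7‑methyl‑3‑[(1E)‑prop‑1‑en‑1‑yl]‑1H‑isochromen‑8‑ol | C/C=C/C1=Cc2ccc(C)c(O)c2CO1 | intermediate
11 | nonan‑2‑one | CCCCCCCC(C)=O | starting material
12 | lithium non‑1‑en‑2‑olate | [Li]OC(=C)CCCCCCC | intermediate
13 | trimethyl(non‑1‑en‑2‑yloxy)silane | C=C(CCCCCCC)O[Si](C)(C)C | intermediate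
14 | (7S)‑7‑hydroxy‑7‑methyl‑3‑[(1E)‑prop‑1‑en‑1‑yl]‑1H‑isochromen‑8(7H)‑one | C/C=C/C1=CC2=C(CO1)C(=O)[C@@](C)(O)C=C2 | intermediate
15 | (7S)‑7‑methyl‑3‑[(1E)‑prop‑1‑en‑1‑yl]‑7‑(trimethylsilyloxy)‑1H‑isochromen‑8(7H)‑one | C/C=C/C1=CC2=C(CO1)C(=O)[C@@](C)(O[Si](C)(C)C)C=C2 | intermediate
16 | 1‑[(6R,7S)‑7‑methyl‑3‑[(1E)‑prop‑1‑en‑1‑yl]‑7,8‑bis(trimethylsilyloxy)‑6,7‑dihydro‑1H‑isochromen‑6‑yl]nonan‑2‑one | C/C=C/C1=CC2=C[C@@H](CC(=O)CCCCCCC)[C@](C)(O[Si](C)(C)C)C(O[Si](C)(C)C)=C2CO1 | intermediate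
17 | (6S,7S)‑7‑hydroxy‑7‑methyl‑6‑(2‑oxononyl)‑3‑[(1E)‑prop‑1‑en‑1‑yl]‑6,7‑dihydro‑1H‑isochromen‑8(5H)‑one | C/C=C/C1=CC2=C(CO1)C(=O)[C@@](C)(O)[C@H](CC(=O)CCCCCCC)C2 | target

**Step count**
Total steps: 7. Longest linear sequence: 5 steps (1 → 3 → 8 → 10 → 14 → 17; steps 1, 3, 4, 6, 7).

**Steps most likely to fail**

Step 6 (hydroxylative dearomatization). Oxygen could also go to C8a, the ee of this reagent class can be moderate, and 14 may dimerise by [4+2] cycloaddition. Dimerisation would break the O2–C3=C4–C4a=C8a–C8=O conjugation, which should slow it; 14 is nevertheless kept cold and used at once. The fallback builds the carbinol by enolate hydroxylation; it sets out from 6 and comes back at 15. Commercial cyclohexane‑1,3‑dione and paraformaldehyde with BF3·OEt2 give the dioxin vinylogous ester 7,8‑dihydro‑4H‑1,3‑benzodioxin‑5(6H)‑one F1. Compound 6 is treated with MeLi·LiBr (desilylative lithiation) and F1 is added at −78 °C; work‑up with 1 M HCl unravels the adduct with carbonyl transposition to 2‑(hydroxymethyl)‑3‑[(3E)‑pent‑3‑en‑1‑yn‑1‑yl]cyclohex‑2‑en‑1‑one F2. AgOTf (5 mol %) closes ring A by 6‑endo oxa‑Michael addition to 3‑[(1E)‑prop‑1‑en‑1‑yl]‑6,7‑dihydro‑1H‑isochromen‑8(5H)‑one F3. LiN(iPr)2 and MeI give racemic 7‑methyl‑3‑[(1E)‑prop‑1‑en‑1‑yl]‑6,7‑dihydro‑1H‑isochromen‑8(5H)‑one F4. NaN(SiMe3)2 followed by the antipode of (camphorylsulfonyl)oxaziridine that gives the S carbinol hydroxylates the tetrasubstituted enolate to (7S)‑7‑hydroxy‑7‑methyl‑3‑[(1E)‑prop‑1‑en‑1‑yl]‑6,7‑dihydro‑1H‑isochromen‑8(5H)‑one F5. Me3SiOTf and Et3N give (7S)‑7‑methyl‑3‑[(1E)‑prop‑1‑en‑1‑yl]‑7,8‑bis(trimethylsilyloxy)‑6,7‑dihydro‑1H‑isochromene F6. Pd(OAc)2 in MeCN (Saegusa–Ito oxidation) introduces the C5–C6 double bond and delivers 15, which enters step 7 at the addition stage.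

Step 7 (the proposed new 1,6‑addition). The enolate could attack the propenyl terminus or C3, the facial preference could be weak, and proton exchange with liberated nonan‑2‑one could scramble the enolate. The fallback uses organocopper chemistry; it sets out from 14 and 11 and comes back at 17. Compound 14 is silylated (Et3SiOTf, 2,6‑lutidine, CH2Cl2, −78 °C) to (7S)‑7‑methyl‑3‑[(1E)‑prop‑1‑en‑1‑yl]‑7‑(triethylsilyloxy)‑1H‑isochromen‑8(7H)‑one F7. Compound 11 is condensed with 1,1‑dimethylhydrazine to nonan‑2‑one N,N‑dimethylhydrazone F8. F8 is deprotonated at its methyl group with LiN(iPr)2, transmetallated with CuBr·SMe2 (0.5 equiv) and added to F7 at −78 °C (azaenolate cuprate 1,6‑addition anti to the bulky silyloxy group). This gives (6S,7S)‑6‑[2‑(2,2‑dimethylhydrazinylidene)nonyl]‑7‑methyl‑3‑[(1E)‑prop‑1‑en‑1‑yl]‑7‑(triethylsilyloxy)‑6,7‑dihydro‑1H‑isochromen‑8(5H)‑one F9. Aqueous Cu(OAc)2 cleaves the hydrazone and HF·pyridine the silyl ether, giving 17.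

Step 4 (cycloisomerization–hydride transfer). Quinoid 9 may react elsewhere, or the enol ether of 10 may be reduced further. The fallback reduces first and cyclises second; it sets out from 8 and comes back at 10. NaBH4 in MeOH at 0 °C gives 2‑(hydroxymethyl)‑6‑methyl‑3‑[(3E)‑pent‑3‑en‑1‑yn‑1‑yl]phenol F10. Ph3PAuNTf2 (2 mol %) in CH2Cl2 then effects 6‑endo‑dig hydroalkoxylation, favoured by the alkenyl substituent on the alkyne, to give 10.

**Further compounds**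
F1 | step 6 | 7,8‑dihydro‑4H‑1,3‑benzodioxin‑5(6H)‑one | O=C1CCCC2=C1COCO2
F2 | step 6 | 2‑(hydroxymethyl)‑3‑[(3E)‑pent‑3‑en‑1‑yn‑1‑yl]cyclohex‑2‑en‑1‑one | C/C=C/C#CC1=C(CO)C(=O)CCC1
F3 | step 6 | 3‑[(1E)‑prop‑1‑en‑1‑yl]‑6,7‑dihydro‑1H‑isochromen‑8(5H)‑one | C/C=C/C1=CC2=C(CO1)C(=O)CCC2
F4 | step 6 | rac‑7‑methyl‑3‑[(1E)‑prop‑1‑en‑1‑yl]‑6,7‑dihydro‑1H‑isochromen‑8(5H)‑one | C/C=C/C1=CC2=C(CO1)C(=O)C(C)CC2
F5 | step 6 | (7S)‑7‑hydroxy‑7‑methyl‑3‑[(1E)‑prop‑1‑en‑1‑yl]‑6,7‑dihydro‑1H‑isochromen‑8(5H)‑one | C/C=C/C1=CC2=C(CO1)C(=O)[C@@](C)(O)CC2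
F6 | step 6 | (7S)‑7‑methyl‑3‑[(1E)‑prop‑1‑en‑1‑yl]‑7,8‑bis(trimethylsilyloxy)‑6,7‑dihydro‑1H‑isochromene | C/C=C/C1=CC2=CC[C@](C)(O[Si](C)(C)C)C(O[Si](C)(C)C)=C2CO1
F7 | step 7 | (7S)‑7‑methyl‑3‑[(1E)‑prop‑1‑en‑1‑yl]‑7‑(triethylsilyloxy)‑1H‑isochromen‑8(7H)‑one | C/C=C/C1=CC2=C(CO1)C(=O)[C@@](C)(O[Si](CC)(CC)CC)C=C2
F8 | step 7 | nonan‑2‑one N,N‑dimethylhydrazone | CCCCCCCC(C)=NN(C)C
F9 | step 7 | (6S,7S)‑6‑[2‑(2,2‑dimethylhydrazinylidene)nonyl]‑7‑methyl‑3‑[(1E)‑prop‑1‑en‑1‑yl]‑7‑(triethylsilyloxy)‑6,7‑dihydro‑1H‑isochromen‑8(5H)‑one | C/C=C/C1=CC2=C(CO1)C(=O)[C@@](C)(O[Si](CC)(CC)CC)[C@H](CC(CCCCCCC)=NN(C)C)C2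
F10 | step 4 | 2‑(hydroxymethyl)‑6‑methyl‑3‑[(3E)‑pent‑3‑en‑1‑yn‑1‑yl]phenol | C/C=C/C#Cc1ccc(C)c(O)c1CO
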